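**Plan**

Core locants used throughout: C1 (CH–OAc), C2 (CH2), C3 (C(OH)i-Pr), C4 (ring-fusion CH), C5 (CH–O-aroyl), C6=C7 (C7 bears CH3), C8 (C=O), C9 (CH2), C10 (ring-fusion C–CH3).
Retrosynthesis: (a) the two ester C–O bonds; (b) the C8 carbonyl oxygen (allylic C–H oxidation) and C6=C7 (ring-closing metathesis), which opens the seven-membered ring; (c) C5–C6 (vinyl addition to a C5 aldehyde); (d) the ring-fusion bond C4–C10, by re-expanding the cyclopentane to a six-membered 2-diazo ketone with C5 as ring carbonyl (Wolff ring contraction); (e) C3–O and C3–i-Pr; (f) C9–C10.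
Forward: the six-membered ring C1–C2–C3–C4–C5–C10 is made from 2-methylcyclohexane-1,3-dione (its carbonyls become C1 and C5), then the cyclopentane C1–C2–C3–C4–C10 by contraction, then the seven-membered ring C4–C10 by metathesis and oxidation.
Enabling feature: C5, the oxygen-bearing carbon that hangs on C4 outside the cyclopentane, can be written back between C4 and C10 as a ketone; because C10 is quaternary, diazo transfer can only go to C4 and only C10 can migrate, and C1 and C5 flank C10 as the carbonyls of a 2,2-disubstituted cyclohexane-1,3-dione do.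
Stereochemistry: C1 and C10 from a CBS desymmetrisation of the dione; C3 from a hydroxyl-directed epoxidation (temporary C5 carbinol) and reductive epoxide opening; C10 passes through the Wolff shift with retention and C4 is set by protonation of the resulting ester enol; C5 from chelation-controlled vinyl addition.

Key step: step 12

**Route**

Step 1
Reactants: 1 2-methylcyclohexane-1,3-dione; 2 but-3-en-2-one
Product: 3 2-methyl-2-(3-oxobutyl)cyclohexane-1,3-dione
Conditions: H2O, AcOH (cat.), hydroquinone (cat.), 75 °C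
Reagents that add atoms: none
Why: Michael addition of the enolised 1,3-dione to the enone in water is the standard entry to the 2,2-disubstituted dione and creates no stereocentre, the quaternary carbon (future C10) still being prochiral.

Step 2
Reactants: 3 2-methyl-2-(3-oxobutyl)cyclohexane-1,3-dione
Product: 4 2-methyl-2-(3-methylbut-3-en-1-yl)cyclohexane-1,3-dione
Conditions: Ph3PCH3Br, KOt-Bu, THF, 0 °C; then 3, −78 → 0 °C
Reagents that add atoms: methyltriphenylphosphonium bromide, C[P+](c1ccccc1)(c1ccccc1)c1ccccc1.[Br-]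
Why: Wittig methylenation should occur only at the unhindered side-chain methyl ketone, because both ring carbonyls flank the quaternary carbon, and it gives the 1,1-disubstituted alkene (C7 with its methyl) needed for the later metathesis.

Step 3
Reactants: 4 2-methyl-2-(3-methylbut-3-en-1-yl)cyclohexane-1,3-dione
Product: 5 (2R,3R)-3-hydroxy-2-methyl-2-(3-methylbut-3-en-1-yl)cyclohexan-1-one
Conditions: (S)-2-methyl-CBS-oxazaborolidine (20 mol%), catecholborane, toluene, −78 °C
Reagents that add atoms: none
Why: Corey–Bakshi–Shibata desymmetrisation of the prochiral dione, in which the catalyst dictates the (R) carbinol (C1) and hydride delivery on the face of the small methyl group, away from the longer chain, selects which carbonyl reacts, so that C1 and the quaternary C10 are set together (hydroxyl trans to methyl) while catecholborane at low temperature leaves the alkene untouched.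

Step 4
Reactants: 5 (2R,3R)-3-hydroxy-2-methyl-2-(3-methylbut-3-en-1-yl)cyclohexan-1-one
Product: 6 (2R,3R)-3-(tert-butyldimethylsilyloxy)-2-methyl-2-(3-methylbut-3-en-1-yl)cyclohexan-1-one
Conditions: t-BuMe2SiOTf, 2,6-lutidine, CH2Cl2, −78 → 0 °C
Reagents that add atoms: tert-butyldimethylsilyl trifluoromethanesulfonate, CC(C)(C)[Si](C)(C)OS(=O)(=O)C(F)(F)F
Why: Silylation of the hindered secondary alcohol protects the C1 oxygen through the basic, reductive and photochemical steps and keeps it from capturing the ketene of step 12, without touching a stereocentre.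

Step 5
Reactants: 6 (2R,3R)-3-(tert-butyldimethylsilyloxy)-2-methyl-2-(3-methylbut-3-en-1-yl)cyclohexan-1-one
Product: 7 (5R,6R)-5-(tert-butyldimethylsilyloxy)-6-methyl-6-(3-methylbut-3-en-1-yl)cyclohex-2-en-1-one
Conditions: 2-iodoxybenzoic acid (IBX), DMSO, 65 °C
Reagents that add atoms: none
Why: IBX dehydrogenation of the ketone can only introduce the C3=C4 double bond because the other α-carbon (C10) is quaternary.

Step 6
Reactants: 7 (5R,6R)-5-(tert-butyldimethylsilyloxy)-6-methyl-6-(3-methylbut-3-en-1-yl)cyclohex-2-en-1-one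
Product: 9 (5R,6R)-5-(tert-butyldimethylsilyloxy)-3-isopropyl-6-methyl-6-(3-methylbut-3-en-1-yl)cyclohex-2-en-1-one, via trimethylsilyl enol ether 8 (not isolated)
Conditions: i-PrMgCl, CuBr·SMe2 (10 mol%), Me3SiCl, THF, −78 °C; then Pd(OAc)2, MeCN, rt
Reagents that add atoms: isopropylmagnesium chloride, CC(C)[Mg]Cl; chlorotrimethylsilane, C[Si](C)(C)Cl (silicon only in 8)
Why: Copper-catalysed conjugate addition with silyl trapping followed by Saegusa–Ito oxidation of the regiodefined silyl enol ether places the isopropyl group on C3 and restores the enone, the transient C3 stereocentre being erased.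

Step 7
Reactants: 9 (5R,6R)-5-(tert-butyldimethylsilyloxy)-3-isopropyl-6-methyl-6-(3-methylbut-3-en-1-yl)cyclohex-2-en-1-one
Product: 10 (1S,5R,6S)-5-(tert-butyldimethylsilyloxy)-3-isopropyl-6-methyl-6-(3-methylbut-3-en-1-yl)cyclohex-2-en-1-ol
Conditions: NaBH4, CeCl3·7H2O, MeOH, −78 → 0 °C
Reagents that add atoms: none
Why: Luche 1,2-reduction, in which axial hydride attack on the half-chair with the silyloxy group pseudo-equatorial comes from the face of the C10 methyl group, anti to the pseudo-axial side chain, so that the new C5 hydroxyl (a temporary directing stereocentre) should be cis to the silyloxy group.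

Step 8
Reactants: 10 (1S,5R,6S)-5-(tert-butyldimethylsilyloxy)-3-isopropyl-6-methyl-6-(3-methylbut-3-en-1-yl)cyclohex-2-en-1-ol
Product: 11 4-(tert-butyldimethylsilyloxy)-6-isopropyl-3-methyl-3-(3-methylbut-3-en-1-yl)-7-oxabicyclo[4.1.0]heptan-2-ol with hydroxyl, epoxide oxygen and silyloxy group on one face
Conditions: VO(acac)2 (5 mol%), t-BuOOH, CH2Cl2, 0 °C → rt
Reagents that add atoms: tert-butyl hydroperoxide, CC(C)(C)OO
Why: Hydroxyl-directed vanadium-catalysed epoxidation delivers oxygen to the allylic alkene on the face of the C5 hydroxyl, which fixes the C3–O bond cis to the C1 silyloxy group and trans to the C10 methyl, and it leaves the remote 1,1-disubstituted alkene alone.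

Step 9
Reactants: 11 the syn epoxy alcohol
Product: 12 4-(tert-butyldimethylsilyloxy)-6-isopropyl-3-methyl-3-(3-methylbut-3-en-1-yl)-7-oxabicyclo[4.1.0]heptan-2-one (epoxide oxygen cis to the silyloxy group)
Conditions: Dess–Martin periodinane, NaHCO3, CH2Cl2, rt
Reagents that add atoms: none
Why: Dess–Martin oxidation of the secondary epoxy alcohol regenerates the C5 ketone under neutral conditions without disturbing the epoxide or the tertiary C3 centre.

Step 10
Reactants: 12 the α,β-epoxy ketone
Product: 13 (2R,3R,5S)-3-(tert-butyldimethylsilyloxy)-5-hydroxy-5-isopropyl-2-methyl-2-(3-methylbut-3-en-1-yl)cyclohexan-1-one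
Conditions: SmI2, THF/MeOH, −90 °C
Reagents that add atoms: none
Why: Samarium diiodide reduction of the α,β-epoxy ketone cleaves only the C4–O bond through the ketyl, so the C3–O bond keeps the configuration set in step 8 and the aldol-type tertiary alcohol is released without dehydration.

Step 11
Reactants: 13 (2R,3R,5S)-3-(tert-butyldimethylsilyloxy)-5-hydroxy-5-isopropyl-2-methyl-2-(3-methylbut-3-en-1-yl)cyclohexan-1-one
Product: 15 (2R,3R,5R)-3-(tert-butyldimethylsilyloxy)-6-diazo-5-hydroxy-5-isopropyl-2-methyl-2-(3-methylbut-3-en-1-yl)cyclohexan-1-one, via trifluoroacetyl ketone 14 (not isolated)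
Conditions: LiN(SiMe3)2 (2.2 equiv), THF, −78 °C, then CF3CO2CH2CF3; then MeSO2N3, Et3N, H2O, MeCN, rt
Reagents that add atoms: 2,2,2-trifluoroethyl trifluoroacetate, O=C(OCC(F)(F)F)C(F)(F)F (atoms only in 14); methanesulfonyl azide, CS(=O)(=O)N=[N+]=[N-]
Why: Deacylative (Regitz-type) diazo transfer, in which the alkoxide–enolate dianion is C-trifluoroacetylated at C4, the only enolisable position since C10 is quaternary, and the activated methine then takes up the diazo group with loss of the trifluoroacetyl unit, no stereocentre being changed.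

Step 12
Reactants: 15 (2R,3R,5R)-3-(tert-butyldimethylsilyloxy)-6-diazo-5-hydroxy-5-isopropyl-2-methyl-2-(3-methylbut-3-en-1-yl)cyclohexan-1-one
Product: 17 methyl (1S,2R,4R,5S)-4-(tert-butyldimethylsilyloxy)-2-hydroxy-2-isopropyl-5-methyl-5-(3-methylbut-3-en-1-yl)cyclopentane-1-carboxylate, via ketene 16 (not isolated)
Conditions: hν (>300 nm, Pyrex), MeOH, 0 °C
Reagents that add atoms: methanol, CO
Why: Photolysis of the cyclic α-diazo ketone, which is locked s-cis, expels N2 with a concerted 1,2-shift of the C10–C5 bond to the diazo carbon C4 (Wolff rearrangement), so the C4–C10 bond forms while C5 is pushed out of the ring as a ketene that methanol traps as the methyl ester. The closest known reaction type is the photochemical Wolff ring contraction of 2-diazocyclohexanones to cyclopentanecarboxylates. The cyclopentane C1–C2–C3–C4–C10 is closed by contraction of the six-membered ring C1–C2–C3–C4–C5–C10 through a suprafacial 1,2-alkyl shift, not by an exo or endo cyclisation, and no other ring is formed. C10 migrates with retention, so the quaternary centre and the centres at C1 and C3 are carried over unchanged, and the new stereocentre C4 is set by protonation of the ester enol from the face of the C3 hydroxyl and the C10 side chain, opposite the isopropyl and methyl groups, which places the ester cis to isopropyl and methyl as the trans ring fusion requires. The step needs site selectivity (only C10 can migrate, being the sole carbon substituent on the carbonyl, and the diazo group can only sit on C4), suppression of carbene pathways (the concerted shift from the s-cis diazo ketone and the absence of hydrogen on C3 rule out 1,2-hydride shift and disfavour O–H insertion and cyclopropanation of the side-chain alkene) and fast intermolecular capture of the ketene, secured by methanol as solvent and by the silyl group on the C1 oxygen, which would otherwise lactonise onto the ketene.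

Step 13
Reactants: 17 methyl (1S,2R,4R,5S)-4-(tert-butyldimethylsilyloxy)-2-hydroxy-2-isopropyl-5-methyl-5-(3-methylbut-3-en-1-yl)cyclopentane-1-carboxylate
Product: 19 (1R)-1-[(1R,2R,4R,5S)-4-(tert-butyldimethylsilyloxy)-2-hydroxy-2-isopropyl-5-methyl-5-(3-methylbut-3-en-1-yl)cyclopentyl]prop-2-en-1-ol, via aldehyde 18 (not isolated)
Conditions: i-Bu2AlH (2.2 equiv), CH2Cl2, −78 °C; then CH2=CHMgBr, −78 → −20 °C
Reagents that add atoms: vinylmagnesium bromide, C=C[Mg]Br
Why: One-pot half-reduction of the ester to the chelated aluminium hemiacetal and Grignard addition to the aldehyde released in situ avoids handling the epimerisable β-hydroxy aldehyde, and in the six-membered chelate through the C3 alkoxide the nucleophile should attack anti to the axial isopropyl group (chelation control), giving the (5R) carbinol.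

Step 14
Reactants: 19 the (5R) allylic alcohol; 20 4-acetoxybenzoyl chloride
Product: 21 (1R)-1-[(1R,2R,4R,5S)-4-(tert-butyldimethylsilyloxy)-2-hydroxy-2-isopropyl-5-methyl-5-(3-methylbut-3-en-1-yl)cyclopentyl]prop-2-en-1-yl 4-acetoxybenzoate
Conditions: pyridine, 4-(dimethylamino)pyridine (cat.), CH2Cl2, 0 °C → rt
Reagents that add atoms: none
Why: Nucleophile-catalysed acylation of the secondary allylic alcohol proceeds with retention at C5 while the hindered tertiary C3 hydroxyl stays free, and the phenol arrives masked as its acetate.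

Step 15
Reactants: 21 the diene ester
Product: 22 (1R,3R,4R,5R,10S)-1-(tert-butyldimethylsilyloxy)-3-hydroxy-3-isopropyl-7,10-dimethylbicyclo[5.3.0]dec-6-en-5-yl 4-acetoxybenzoate (core locants)
Conditions: second-generation Grubbs catalyst [RuCl2(=CHPh)(H2IMes)(PCy3)] (5 mol%), CH2Cl2 (0.005 M), 40 °C
Reagents that add atoms: none
Why: Ring-closing metathesis between the vinyl group and the 1,1-disubstituted alkene closes the seven-membered ring as its trisubstituted C6=C7 alkene with loss of ethene, the trans ring fusion being already fixed at C4 and C10.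

Step 16
Reactants: 22 the bicyclic alkene
Product: 23 (1R,3R,4R,5R,10S)-1-(tert-butyldimethylsilyloxy)-3-hydroxy-3-isopropyl-7,10-dimethyl-8-oxobicyclo[5.3.0]dec-6-en-5-yl 4-acetoxybenzoate (core locants)
Conditions: Mn(OAc)3·2H2O (10 mol%), t-BuOOH, 3 Å MS, EtOAc, rt
Reagents that add atoms: tert-butyl hydroperoxide, CC(C)(C)OO
Why: Radical allylic C–H oxidation with tert-butyl hydroperoxide under trivalent manganese catalysis should convert the only allylic methylene (C8) into the enone carbonyl, since the other ring allylic position C5 is a deactivated acyloxy methine and the C7 methyl is a less reactive primary site.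

Step 17
Reactants: 23 the silylated enone
Product: 24 (1R,3R,4R,5R,10S)-1,3-dihydroxy-3-isopropyl-7,10-dimethyl-8-oxobicyclo[5.3.0]dec-6-en-5-yl 4-acetoxybenzoate (core locants)
Conditions: HF·pyridine, pyridine/THF, 0 °C → rt
Reagents that add atoms: none
Why: Fluoride-mediated cleavage of the silyl ether under buffered acidic conditions frees the C1 hydroxyl without touching the aryl acetate, the allylic ester or the enone.

Step 18
Reactants: 24 the C1 alcohol
Product: 26 the target, via diacetate 25 (not isolated)
Conditions: Ac2O, pyridine, 4-(dimethylamino)pyridine (cat.), CH2Cl2, rt; then concentrate, NH4OAc, MeOH/H2O (4:1), rt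
Reagents that add atoms: acetic anhydride, CC(=O)OC(C)=O
Why: Acetylation of the secondary C1 hydroxyl (the tertiary C3 hydroxyl is too hindered to react) followed by chemoselective solvolysis of the phenolic acetate, a far better acyl donor than the alkyl acetate or the benzoate-type ester, unmasks the phenol and completes the target.

**Compound list**

1 | 2-methylcyclohexane-1,3-dione | CC1C(=O)CCCC1=O | starting material
2 | but-3-en-2-one | CC(=O)C=C | starting material
3 | 2-methyl-2-(3-oxobutyl)cyclohexane-1,3-dione | CC(=O)CCC1(C)C(=O)CCCC1=O | intermediate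
4 | 2-methyl-2-(3-methylbut-3-en-1-yl)cyclohexane-1,3-dione | C=C(C)CCC1(C)C(=O)CCCC1=O | intermediate
5 | (2R,3R)-3-hydroxy-2-methyl-2-(3-methylbut-3-en-1-yl)cyclohexan-1-one | O=C1CCC[C@@H](O)[C@@]1(C)CCC(C)=C | intermediate
6 | (2R,3R)-3-(tert-butyldimethylsilyloxy)-2-methyl-2-(3-methylbut-3-en-1-yl)cyclohexan-1-one | O=C1CCC[C@@H](O[Si](C)(C)C(C)(C)C)[C@@]1(C)CCC(C)=C | intermediate
7 | (5R,6R)-5-(tert-butyldimethylsilyloxy)-6-methyl-6-(3-methylbut-3-en-1-yl)cyclohex-2-en-1-one | O=C1C=CC[C@@H](O[Si](C)(C)C(C)(C)C)[C@@]1(C)CCC(C)=C | intermediate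
8 | trimethylsilyl enol ether of the 3-isopropyl ketone (isopropyl trans to the silyloxy group) | C[Si](C)(C)OC1=C[C@H](C(C)C)C[C@@H](O[Si](C)(C)C(C)(C)C)[C@@]1(C)CCC(C)=C | intermediate
9 | (5R,6R)-5-(tert-butyldimethylsilyloxy)-3-isopropyl-6-methyl-6-(3-methylbut-3-en-1-yl)cyclohex-2-en-1-one | O=C1C=C(C(C)C)C[C@@H](O[Si](C)(C)C(C)(C)C)[C@@]1(C)CCC(C)=C | intermediate
10 | (1S,5R,6S)-5-(tert-butyldimethylsilyloxy)-3-isopropyl-6-methyl-6-(3-methylbut-3-en-1-yl)cyclohex-2-en-1-ol | O[C@H]1C=C(C(C)C)C[C@@H](O[Si](C)(C)C(C)(C)C)[C@@]1(C)CCC(C)=C | intermediate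
11 | 4-(tert-butyldimethylsilyloxy)-6-isopropyl-3-methyl-3-(3-methylbut-3-en-1-yl)-7-oxabicyclo[4.1.0]heptan-2-ol, hydroxyl, epoxide oxygen and silyloxy group on one face | O[C@H]1[C@H]2O[C@@]2(C(C)C)C[C@@H](O[Si](C)(C)C(C)(C)C)[C@@]1(C)CCC(C)=C | intermediate
12 | 4-(tert-butyldimethylsilyloxy)-6-isopropyl-3-methyl-3-(3-methylbut-3-en-1-yl)-7-oxabicyclo[4.1.0]heptan-2-one, epoxide oxygen cis to the silyloxy group | O=C1[C@H]2O[C@@]2(C(C)C)C[C@@H](O[Si](C)(C)C(C)(C)C)[C@@]1(C)CCC(C)=C | intermediate
13 | (2R,3R,5S)-3-(tert-butyldimethylsilyloxy)-5-hydroxy-5-isopropyl-2-methyl-2-(3-methylbut-3-en-1-yl)cyclohexan-1-one | O=C1C[C@](O)(C(C)C)C[C@@H](O[Si](C)(C)C(C)(C)C)[C@@]1(C)CCC(C)=C | intermediate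
14 | 6-trifluoroacetyl derivative of 13 | O=C1C(C(=O)C(F)(F)F)[C@](O)(C(C)C)C[C@@H](O[Si](C)(C)C(C)(C)C)[C@@]1(C)CCC(C)=C | intermediate
15 | (2R,3R,5R)-3-(tert-butyldimethylsilyloxy)-6-diazo-5-hydroxy-5-isopropyl-2-methyl-2-(3-methylbut-3-en-1-yl)cyclohexan-1-one | O=C1C(=[N+]=[N-])[C@](O)(C(C)C)C[C@@H](O[Si](C)(C)C(C)(C)C)[C@@]1(C)CCC(C)=C | intermediate
16 | ring-contracted cyclopentylidene ketene | O=C=C1[C@](O)(C(C)C)C[C@@H](O[Si](C)(C)C(C)(C)C)[C@@]1(C)CCC(C)=C | intermediate
17 | methyl (1S,2R,4R,5S)-4-(tert-butyldimethylsilyloxy)-2-hydroxy-2-isopropyl-5-methyl-5-(3-methylbut-3-en-1-yl)cyclopentane-1-carboxylate | COC(=O)[C@@H]1[C@](O)(C(C)C)C[C@@H](O[Si](C)(C)C(C)(C)C)[C@@]1(C)CCC(C)=C | intermediate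
18 | the corresponding cyclopentane-1-carbaldehyde (formed from its aluminium hemiacetal) | O=C[C@@H]1[C@](O)(C(C)C)C[C@@H](O[Si](C)(C)C(C)(C)C)[C@@]1(C)CCC(C)=C | intermediate
19 | (1R)-1-[(1R,2R,4R,5S)-4-(tert-butyldimethylsilyloxy)-2-hydroxy-2-isopropyl-5-methyl-5-(3-methylbut-3-en-1-yl)cyclopentyl]prop-2-en-1-ol | C=C[C@@H](O)[C@@H]1[C@](O)(C(C)C)C[C@@H](O[Si](C)(C)C(C)(C)C)[C@@]1(C)CCC(C)=C | intermediate
20 | 4-acetoxybenzoyl chloride | CC(=O)Oc1ccc(cc1)C(Cl)=O | starting material
21 | (1R)-1-[(1R,2R,4R,5S)-4-(tert-butyldimethylsilyloxy)-2-hydroxy-2-isopropyl-5-methyl-5-(3-methylbut-3-en-1-yl)cyclopentyl]prop-2-en-1-yl 4-acetoxybenzoate | C=C[C@@H](OC(=O)c1ccc(OC(C)=O)cc1)[C@@H]2[C@](O)(C(C)C)C[C@@H](O[Si](C)(C)C(C)(C)C)[C@@]2(C)CCC(C)=C | intermediate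
22 | (1R,3R,4R,5R,10S)-1-(tert-butyldimethylsilyloxy)-3-hydroxy-3-isopropyl-7,10-dimethylbicyclo[5.3.0]dec-6-en-5-yl 4-acetoxybenzoate (core locants) | CC(C)(C)[Si](C)(C)O[C@@H]1C[C@@](O)(C(C)C)[C@H]2[C@H](OC(=O)c3ccc(OC(C)=O)cc3)C=C(C)CC[C@]12C | intermediate
23 | 8-oxo derivative of 22 | CC(C)(C)[Si](C)(C)O[C@@H]1C[C@@](O)(C(C)C)[C@H]2[C@H](OC(=O)c3ccc(OC(C)=O)cc3)C=C(C)C(=O)C[C@]12C | intermediate
24 | (1R,3R,4R,5R,10S)-1,3-dihydroxy-3-isopropyl-7,10-dimethyl-8-oxobicyclo[5.3.0]dec-6-en-5-yl 4-acetoxybenzoate (core locants) | O[C@@H]1C[C@@](O)(C(C)C)[C@H]2[C@H](OC(=O)c3ccc(OC(C)=O)cc3)C=C(C)C(=O)C[C@]12C | intermediate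
25 | 1-O-acetyl derivative of 24 (diacetate) | CC(=O)O[C@@H]1C[C@@](O)(C(C)C)[C@H]2[C@H](OC(=O)c3ccc(OC(C)=O)cc3)C=C(C)C(=O)C[C@]12C | intermediate
26 | (1R,3R,4R,5R,10S)-1-acetoxy-3-hydroxy-3-isopropyl-7,10-dimethyl-8-oxobicyclo[5.3.0]dec-6-en-5-yl 4-hydroxybenzoate (core locants) | CC(=O)O[C@@H]1C[C@@](O)(C(C)C)[C@H]2[C@H](OC(=O)c3ccc(O)cc3)C=C(C)C(=O)C[C@]12C | target

**Step count and risks**

Total step count: 18. Longest linear sequence: 18 steps (1 → 26).

The three steps most likely to fail:

Step 12. The shift itself is secure, but protonation of the ester enol at C4 may show poor facial selectivity, and slow capture of the ketene would let carbene-type side reactions compete. The fallback sets out from 15 and accepts the photolysate as a mixture containing the C4-epimeric methyl ester F1. Because F1 and 17 share one enolate, deprotonation with LiN(i-Pr)2 (2.2 equiv, THF, −78 °C) to the alkoxide–enolate and quenching with a hindered proton donor (2,6-di-tert-butyl-4-methylphenol) sets C4 in a separate kinetic enolate protonation from the face opposite the isopropyl and methyl groups. This comes back to the route at 17.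

Step 13. Loss of chelation control, or epimerisation of the transient aldehyde at C4, would erode the facial selectivity at C5. The fallback sets out from 17. If reduction and vinyl addition deliver mainly the (5S) allylic alcohol F2, that epimer is esterified under Mitsunobu conditions (4-acetoxybenzoic acid, PPh3, diisopropyl azodicarboxylate, toluene, 0 °C), which forms the C5–O bond with inversion. This comes back to the route at 21 without the acid chloride 20.

Step 16. The radical C–H oxidation may lack site selectivity (attack at the C7 methyl group or transposition of the allylic radical) or may over-oxidise. The fallback sets out from 22 and uses SeO2 (cat.)/t-BuOOH in CH2Cl2, an ene and [2,3]-sigmatropic sequence that functionalises the ring methylene on the more substituted alkene terminus, to give the C8 allylic alcohol F3. Dess–Martin periodinane then oxidises F3, and the route is rejoined at 23.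

Further compounds
F1 | step 12 | methyl (1R,2R,4R,5S)-4-(tert-butyldimethylsilyloxy)-2-hydroxy-2-isopropyl-5-methyl-5-(3-methylbut-3-en-1-yl)cyclopentane-1-carboxylate (C4 epimer of 17) | COC(=O)[C@H]1[C@](O)(C(C)C)C[C@@H](O[Si](C)(C)C(C)(C)C)[C@@]1(C)CCC(C)=C
F2 | step 13 | (1S)-1-[(1R,2R,4R,5S)-4-(tert-butyldimethylsilyloxy)-2-hydroxy-2-isopropyl-5-methyl-5-(3-methylbut-3-en-1-yl)cyclopentyl]prop-2-en-1-ol (C5 epimer of 19) | C=C[C@H](O)[C@@H]1[C@](O)(C(C)C)C[C@@H](O[Si](C)(C)C(C)(C)C)[C@@]1(C)CCC(C)=C
F3 | step 16 | 8-hydroxy derivative of 22 (C8 allylic alcohol, configuration at C8 not defined) | CC(C)(C)[Si](C)(C)O[C@@H]1C[C@@](O)(C(C)C)[C@H]2[C@H](OC(=O)c3ccc(OC(C)=O)cc3)C=C(C)C(O)C[C@]12C
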